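C–N and C–C cuts: N–CH3 first, then C1–CH3 (back to a 3,4-dihydroisoquinolin-1-one), then C1–C8a together with N2–C3 (back to a 3-aryl-2-methylpropanoic acid), and last the C7–C1′ biaryl bond and the C3=C4 olefin of the side chain.
Enabling feature: in the nitrogen ring, N2 lies between C1 and C3. C1 can therefore enter as a carboxyl carbon on C3 and move to the far side of nitrogen by a Curtius shift. C8a of the benzo ring is ortho to the 8-OMe and para to the 6-OMe, so it can capture that carbon.
Forward order: second naphthalene ring (Stobbe condensation, Friedel–Crafts acylation), side-chain olefination, Suzuki biaryl coupling, hydrogenation, closure of the nitrogen ring, then the two methyl groups.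
Stereochemistry: C3 (S) comes from a ruthenium-catalysed enantioselective hydrogenation and passes through the shift with retention. C1 (R) comes from hydride addition to C1=N under control of C3 (1,3-cis).

Key step: step 12

Assumption: the SMILES fixes C1 as R and C3 as S (1,3-cis) but gives no sense for the C7–C1′ axis; that axis becomes stereogenic in step 12, is left uncontrolled, and 19–25 are carried as the pair of rotational isomers about it, to be parted by HPLC at the end if one is wanted.

Step 1
Reactants: 1 2-bromo-5-methoxybenzaldehyde; 2 diethyl succinate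
Product: 3 (3E)-4-(2-bromo-5-methoxyphenyl)-3-(ethoxycarbonyl)but-3-enoic acid
Conditions: KOt-Bu, t-BuOH, reflux; then aq HCl
Reagents that add atoms: none
Why: Stobbe condensation: the succinate enolate adds to the non-enolisable aldehyde and the sequence ends irreversibly in a carboxylate salt, with the E half-ester (aryl group and CH2CO2H on the same side of the double bond, as the next ring closure needs) as the expected main isomer.

Step 2
Reactants: 3 (3E)-4-(2-bromo-5-methoxyphenyl)-3-(ethoxycarbonyl)but-3-enoic acid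
Product: 5 ethyl 4-acetoxy-8-bromo-5-methoxynaphthalene-2-carboxylate, via naphthol ester 4 (not isolated)
Conditions: Ac2O, NaOAc, reflux
Reagents that add atoms: acetic anhydride, CC(=O)OC(C)=O
Why: Intramolecular Friedel–Crafts acylation of the acid activated by acetic anhydride: bromine blocks one ortho position, so the ring can close only at the carbon ortho to the methoxy group, and the naphthol 4 that results from enolisation is acetylated at once, which protects it from oxidation.

Step 3
Reactants: 5 ethyl 4-acetoxy-8-bromo-5-methoxynaphthalene-2-carboxylate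
Product: 6 5-bromo-3-(hydroxymethyl)-8-methoxynaphthalen-1-ol
Conditions: LiAlH4, THF, 0 °C; then aq HCl
Reagents that add atoms: none
Why: Ester reduction with LiAlH4 takes the ethyl ester to the primary alcohol and cleaves the aryl acetate in the same operation, while the aryl bromide is not attacked at this temperature.

Step 4
Reactants: 6 5-bromo-3-(hydroxymethyl)-8-methoxynaphthalen-1-ol
Product: 7 (8-bromo-4,5-dimethoxynaphthalen-2-yl)methanol
Conditions: MeI, K2CO3, acetone, reflux
Reagents that add atoms: iodomethane, CI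
Why: Williamson ether synthesis: K2CO3 deprotonates only the naphthol and not the benzylic alcohol, so methylation is confined to the phenolic oxygen.

Step 5
Reactants: 7 (8-bromo-4,5-dimethoxynaphthalen-2-yl)methanol
Product: 8 1-bromo-7-(bromomethyl)-4,5-dimethoxynaphthalene
Conditions: CBr4, PPh3, CH2Cl2, 0 °C
Reagents that add atoms: tetrabromomethane, BrC(Br)(Br)Br
Why: Appel reaction: the primary benzylic alcohol is turned into the bromide under neutral conditions that leave the aryl ethers and the aryl bromide alone.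

Step 6
Reactants: 8 1-bromo-7-(bromomethyl)-4,5-dimethoxynaphthalene
Product: 9 1-bromo-4,5-dimethoxy-7-methylnaphthalene
Conditions: LiEt3BH, THF, 0 °C
Reagents that add atoms: none
Why: SN2 displacement of bromide by hydride: LiEt3BH reacts with a benzylic bromide far faster than with an aryl bromide, so only the CH2Br group is reduced to CH3.

Step 7
Reactants: 9 1-bromo-4,5-dimethoxy-7-methylnaphthalene
Product: 10 2-(4,5-dimethoxy-7-methylnaphthalen-1-yl)-4,4,5,5-tetramethyl-1,3,2-dioxaborolane
Conditions: B2pin2, PdCl2(dppf) (cat.), KOAc, 1,4-dioxane, 90 °C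
Reagents that add atoms: bis(pinacolato)diboron, CC1(C)OB(OC1(C)C)B1OC(C)(C)C(C)(C)O1
Why: Miyaura borylation: zerovalent palladium inserts into the C–Br bond and acetate-assisted transmetalation with B2pin2 gives a storable boronate without recourse to an organolithium.

Step 8
Reactants: 11 4-bromo-3,5-dimethoxybenzaldehyde; 12 triethyl 2-phosphonopropionate
Product: 13 ethyl (2E)-3-(4-bromo-3,5-dimethoxyphenyl)-2-methylprop-2-enoate
Conditions: NaH, THF, 0 °C to rt
Reagents that add atoms: none
Why: Horner–Wadsworth–Emmons olefination: the stabilised α-methyl phosphonate anion and an aromatic aldehyde give the trisubstituted enoate with the aryl group trans to the ester (E), the geometry on which the later hydrogenation depends.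

Step 9
Reactants: 10 2-(4,5-dimethoxy-7-methylnaphthalen-1-yl)-4,4,5,5-tetramethyl-1,3,2-dioxaborolane; 13 ethyl (2E)-3-(4-bromo-3,5-dimethoxyphenyl)-2-methylprop-2-enoate
Product: 14 ethyl (2E)-3-[3,5-dimethoxy-4-(4,5-dimethoxy-7-methylnaphthalen-1-yl)phenyl]-2-methylprop-2-enoate
Conditions: Pd(OAc)2 (cat.), SPhos (2-dicyclohexylphosphino-2′,6′-dimethoxybiphenyl), K3PO4, toluene/H2O, 100 °C
Reagents that add atoms: none
Why: Suzuki–Miyaura coupling: the bromide is activated by the para enoate, the bulky electron-rich ligand SPhos suits biaryls with three ortho substituents, and boron is placed on the naphthalene because 2,6-dimethoxyarylboron compounds protodeboronate easily.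

Step 10
Reactants: 14 ethyl (2E)-3-[3,5-dimethoxy-4-(4,5-dimethoxy-7-methylnaphthalen-1-yl)phenyl]-2-methylprop-2-enoate
Product: 15 (2E)-3-[3,5-dimethoxy-4-(4,5-dimethoxy-7-methylnaphthalen-1-yl)phenyl]-2-methylprop-2-enoic acid
Conditions: LiOH, THF/MeOH/H2O, 50 °C; then aq HCl
Reagents that add atoms: lithium hydroxide, [Li+].[OH-]
Why: Saponification: hydroxide cleaves the ethyl ester by acyl substitution without touching the double-bond geometry or the aryl ethers, and frees the carboxyl group that the hydrogenation catalyst needs as an anchor.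

Step 11
Reactants: 15 (2E)-3-[3,5-dimethoxy-4-(4,5-dimethoxy-7-methylnaphthalen-1-yl)phenyl]-2-methylprop-2-enoic acid
Product: 16 (2S)-3-[3,5-dimethoxy-4-(4,5-dimethoxy-7-methylnaphthalen-1-yl)phenyl]-2-methylpropanoic acid
Conditions: Ru(OAc)2[(S)-H8-BINAP] (cat.), H2 (low pressure, a few bar), MeOH/CH2Cl2, rt
Reagents that add atoms: none
Why: Noyori-type asymmetric hydrogenation: the acid binds to ruthenium as a carboxylate and H2 is delivered to one face of the E-olefin; the partly hydrogenated ligand H8-BINAP is chosen because parent BINAP is known to be much less selective for α-methylcinnamic acids, and the (S)-ligand because it gives the (S)-acids from tiglic acid and α-methylcinnamic acid, which sets the future C3 as S.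

Step 12
Reactants: 16 (2S)-3-[3,5-dimethoxy-4-(4,5-dimethoxy-7-methylnaphthalen-1-yl)phenyl]-2-methylpropanoic acid
Product: 19 (3S)-7-(4,5-dimethoxy-7-methylnaphthalen-1-yl)-6,8-dimethoxy-3-methyl-3,4-dihydroisoquinolin-1(2H)-one, via acyl azide 17 (not isolated), via isocyanate 18 (not isolated)
Conditions: DPPA, Et3N, toluene, rt then 90 °C; cool, BF3·OEt2 (excess), 0 °C to rt; aq NaHCO3
Reagents that add atoms: diphenylphosphoryl azide, [N-]=[N+]=NP(=O)(Oc1ccccc1)Oc1ccccc1
Why: DPPA transfers azide to the carboxylate of 16 to give acyl azide 17, which on warming loses N2 while C3 migrates from the carbonyl carbon to nitrogen in a concerted 1,2-shift with retention, so the old carboxyl carbon becomes the isocyanate carbon of 18 and the N2–C3 bond exists with C3 still S. BF3 then binds the isocyanate oxygen, C8a attacks the sp carbon in an intramolecular Friedel–Crafts carbamoylation, and loss of the ring proton restores the arene and gives the lactam (C1–C8a). The closest known chemistry is the Curtius rearrangement of 3-arylpropanoic acids followed by acid-promoted cyclisation of the 2-arylethyl isocyanates to 3,4-dihydroisoquinolin-1-ones. The single ring formed is six-membered and closes 6-endo-dig with respect to the N=C bond, which ends up inside the ring. No new stereogenic carbon arises, the only stereochemical demand is retention at C3, which is inherent in the shift, and the biaryl axis becomes stereogenic here without control. Regioselectivity is not at stake, because the two free positions ortho to the side chain are interchanged by the local symmetry of the 3,5-dimethoxy-4-aryl ring and give the same constitution, each lying ortho to one and para to the other methoxy group; the tether cannot reach the electron-rich naphthalene, and BF3·OEt2 is used in excess because the diphenyl phosphate salt ties up part of it.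

Step 13
Reactants: 19 (3S)-7-(4,5-dimethoxy-7-methylnaphthalen-1-yl)-6,8-dimethoxy-3-methyl-3,4-dihydroisoquinolin-1(2H)-one
Product: 20 tert-butyl (3S)-7-(4,5-dimethoxy-7-methylnaphthalen-1-yl)-6,8-dimethoxy-3-methyl-1-oxo-3,4-dihydroisoquinoline-2(1H)-carboxylate
Conditions: Boc2O, DMAP, MeCN, rt
Reagents that add atoms: di-tert-butyl dicarbonate, CC(C)(C)OC(=O)OC(=O)OC(C)(C)C
Why: DMAP-catalysed N-acylation: the Boc group turns the unreactive, electron-rich benzolactam into an imide-like system whose ring carbonyl accepts carbon nucleophiles.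

Step 14
Reactants: 20 tert-butyl (3S)-7-(4,5-dimethoxy-7-methylnaphthalen-1-yl)-6,8-dimethoxy-3-methyl-1-oxo-3,4-dihydroisoquinoline-2(1H)-carboxylate
Product: 21 tert-butyl N-[(2S)-1-[2-acetyl-3,5-dimethoxy-4-(4,5-dimethoxy-7-methylnaphthalen-1-yl)phenyl]propan-2-yl]carbamate
Conditions: MeMgBr, THF, −78 to −20 °C; aq NH4Cl
Reagents that add atoms: methylmagnesium bromide, C[Mg]Br
Why: Grignard addition to an N-Boc lactam with ring opening: MeMgBr attacks the ring carbonyl rather than the tert-butyl-shielded carbamate carbonyl, the carbamate nitrogen leaves as its anion, and the doubly ortho-substituted aryl methyl ketone is too hindered for a second addition at low temperature.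

Step 15
Reactants: 21 tert-butyl N-[(2S)-1-[2-acetyl-3,5-dimethoxy-4-(4,5-dimethoxy-7-methylnaphthalen-1-yl)phenyl]propan-2-yl]carbamate
Product: 24 (1R,3S)-7-(4,5-dimethoxy-7-methylnaphthalen-1-yl)-6,8-dimethoxy-1,3-dimethyl-1,2,3,4-tetrahydroisoquinoline, via amino ketone 22 (not isolated), via dihydroisoquinoline 23 (not isolated)
Conditions: TFA, CH2Cl2, 0 °C to rt; evaporate; Et3N, MeOH, rt; NaBH4, 0 °C
Reagents that add atoms: none
Why: Boc acidolysis, condensation and imine reduction: the freed amine closes on the ortho acetyl group to the six-membered cyclic imine, and borohydride adds axially to C1 on the face away from the C3 methyl group, so H-1 and H-3 end up on the same side and C1 becomes R (1,3-cis), as is general for 1,3-dimethyl-3,4-dihydroisoquinolines.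

Step 16
Reactants: 24 (1R,3S)-7-(4,5-dimethoxy-7-methylnaphthalen-1-yl)-6,8-dimethoxy-1,3-dimethyl-1,2,3,4-tetrahydroisoquinoline
Product: 25 ancistrobrevine A, (1R,3S)-7-(4,5-dimethoxy-7-methylnaphthalen-1-yl)-6,8-dimethoxy-1,2,3-trimethyl-1,2,3,4-tetrahydroisoquinoline
Conditions: aq HCHO, NaBH(OAc)3, 1,2-dichloroethane, rt
Reagents that add atoms: formaldehyde, C=O
Why: Reductive amination: formaldehyde and NaBH(OAc)3 methylate the hindered secondary amine under mild, nearly neutral conditions that leave the benzylic centre C1 and C3 untouched.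

Compound list
1 | 2-bromo-5-methoxybenzaldehyde | COc1ccc(Br)c(C=O)c1 | starting material
2 | diethyl succinate | CCOC(=O)CCC(=O)OCC | starting material
3 | (3E)-4-(2-bromo-5-methoxyphenyl)-3-(ethoxycarbonyl)but-3-enoic acid | CCOC(=O)/C(CC(=O)O)=C/c1cc(OC)ccc1Br | intermediate
4 | ethyl 8-bromo-4-hydroxy-5-methoxynaphthalene-2-carboxylate (not isolated) | CCOC(=O)c1cc(O)c2c(OC)ccc(Br)c2c1 | intermediate
5 | ethyl 4-acetoxy-8-bromo-5-methoxynaphthalene-2-carboxylate | CCOC(=O)c1cc(OC(C)=O)c2c(OC)ccc(Br)c2c1 | intermediate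
6 | 5-bromo-3-(hydroxymethyl)-8-methoxynaphthalen-1-ol | OCc1cc(O)c2c(OC)ccc(Br)c2c1 | intermediate
7 | (8-bromo-4,5-dimethoxynaphthalen-2-yl)methanol | OCc1cc(OC)c2c(OC)ccc(Br)c2c1 | intermediate
8 | 1-bromo-7-(bromomethyl)-4,5-dimethoxynaphthalene | BrCc1cc(OC)c2c(OC)ccc(Br)c2c1 | intermediate
9 | 1-bromo-4,5-dimethoxy-7-methylnaphthalene | Cc1cc(OC)c2c(OC)ccc(Br)c2c1 | intermediate
10 | 2-(4,5-dimethoxy-7-methylnaphthalen-1-yl)-4,4,5,5-tetramethyl-1,3,2-dioxaborolane | Cc1cc(OC)c2c(OC)ccc(B3OC(C)(C)C(C)(C)O3)c2c1 | intermediate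
11 | 4-bromo-3,5-dimethoxybenzaldehyde | COc1cc(C=O)cc(OC)c1Br | starting material
12 | triethyl 2-phosphonopropionate | CCOC(=O)C(C)P(=O)(OCC)OCC | starting material
13 | ethyl (2E)-3-(4-bromo-3,5-dimethoxyphenyl)-2-methylprop-2-enoate | CCOC(=O)/C(C)=C/c1cc(OC)c(Br)c(OC)c1 | intermediate
14 | ethyl (2E)-3-[3,5-dimethoxy-4-(4,5-dimethoxy-7-methylnaphthalen-1-yl)phenyl]-2-methylprop-2-enoate | CCOC(=O)/C(C)=C/c1cc(OC)c(-c2ccc(OC)c3c(OC)cc(C)cc23)c(OC)c1 | intermediate
15 | (2E)-3-[3,5-dimethoxy-4-(4,5-dimethoxy-7-methylnaphthalen-1-yl)phenyl]-2-methylprop-2-enoic acid | OC(=O)/C(C)=C/c1cc(OC)c(-c2ccc(OC)c3c(OC)cc(C)cc23)c(OC)c1 | intermediate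
16 | (2S)-3-[3,5-dimethoxy-4-(4,5-dimethoxy-7-methylnaphthalen-1-yl)phenyl]-2-methylpropanoic acid | C[C@@H](Cc1cc(OC)c(-c2ccc(OC)c3c(OC)cc(C)cc23)c(OC)c1)C(=O)O | intermediate
17 | (2S)-3-[3,5-dimethoxy-4-(4,5-dimethoxy-7-methylnaphthalen-1-yl)phenyl]-2-methylpropanoyl azide (not isolated) | C[C@@H](Cc1cc(OC)c(-c2ccc(OC)c3c(OC)cc(C)cc23)c(OC)c1)C(=O)N=[N+]=[N-] | intermediate
18 | 1-{4-[(2S)-2-isocyanatopropyl]-2,6-dimethoxyphenyl}-4,5-dimethoxy-7-methylnaphthalene (not isolated) | C[C@@H](Cc1cc(OC)c(-c2ccc(OC)c3c(OC)cc(C)cc23)c(OC)c1)N=C=O | intermediate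
19 | (3S)-7-(4,5-dimethoxy-7-methylnaphthalen-1-yl)-6,8-dimethoxy-3-methyl-3,4-dihydroisoquinolin-1(2H)-one | COc1cc2c(c(OC)c1-c1ccc(OC)c3c(OC)cc(C)cc13)C(=O)N[C@@H](C)C2 | intermediate
20 | tert-butyl (3S)-7-(4,5-dimethoxy-7-methylnaphthalen-1-yl)-6,8-dimethoxy-3-methyl-1-oxo-3,4-dihydroisoquinoline-2(1H)-carboxylate | COc1cc2c(c(OC)c1-c1ccc(OC)c3c(OC)cc(C)cc13)C(=O)N(C(=O)OC(C)(C)C)[C@@H](C)C2 | intermediate
21 | tert-butyl N-[(2S)-1-[2-acetyl-3,5-dimethoxy-4-(4,5-dimethoxy-7-methylnaphthalen-1-yl)phenyl]propan-2-yl]carbamate | C[C@@H](Cc1cc(OC)c(-c2ccc(OC)c3c(OC)cc(C)cc23)c(OC)c1C(C)=O)NC(=O)OC(C)(C)C | intermediate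
22 | 1-{6-[(2S)-2-aminopropyl]-2,4-dimethoxy-3-(4,5-dimethoxy-7-methylnaphthalen-1-yl)phenyl}ethan-1-one (not isolated) | C[C@@H](Cc1cc(OC)c(-c2ccc(OC)c3c(OC)cc(C)cc23)c(OC)c1C(C)=O)N | intermediate
23 | (3S)-7-(4,5-dimethoxy-7-methylnaphthalen-1-yl)-6,8-dimethoxy-1,3-dimethyl-3,4-dihydroisoquinoline (not isolated) | COc1cc2c(c(OC)c1-c1ccc(OC)c3c(OC)cc(C)cc13)C(C)=N[C@@H](C)C2 | intermediate
24 | (1R,3S)-7-(4,5-dimethoxy-7-methylnaphthalen-1-yl)-6,8-dimethoxy-1,3-dimethyl-1,2,3,4-tetrahydroisoquinoline | COc1cc2c(c(OC)c1-c1ccc(OC)c3c(OC)cc(C)cc13)[C@@H](C)N[C@@H](C)C2 | intermediate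
25 | ancistrobrevine A, (1R,3S)-7-(4,5-dimethoxy-7-methylnaphthalen-1-yl)-6,8-dimethoxy-1,2,3-trimethyl-1,2,3,4-tetrahydroisoquinoline | COc1cc2c(c(OC)c1-c1ccc(OC)c3c(OC)cc(C)cc13)[C@@H](C)N(C)[C@@H](C)C2 | target

Total step count: 16.
Longest linear sequence: 15 steps (steps 1–7 and 9–16, from 1). Step 8 is the only step of the short branch.

Steps most likely to fail

Step 12. The Lewis acid may be tied up by the triethylammonium diphenyl phosphate left from the azide transfer. Hydrolysis of the isocyanate with urea formation, or its oligomerisation, could then outrun ring closure. The fallback separates the two events and changes the electrophile while forming the same bonds. From 16 the Curtius rearrangement is run as before, but the isocyanate is quenched with methanol to give the isolable methyl N-[(2S)-1-[3,5-dimethoxy-4-(4,5-dimethoxy-7-methylnaphthalen-1-yl)phenyl]propan-2-yl]carbamate F1. Activation of the carbamate with Tf2O and DMAP in CH2Cl2 at 0 °C (a Bischler–Napieralski-type closure) forms C1–C8a and gives the lactim ether (3S)-1,6,8-trimethoxy-3-methyl-7-(4,5-dimethoxy-7-methylnaphthalen-1-yl)-3,4-dihydroisoquinoline F2. Dilute HCl in THF hydrolyses this, and the route is rejoined at 19.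

Step 14. The Grignard reagent may attack the carbamate carbonyl instead, which would remove the Boc group and return the lactam. It may also fail to add at all to a ring carbonyl that is both hindered and deactivated by the ortho and para methoxy groups. The fallback replaces carbonyl addition by cross-coupling. From 19, POCl3 in toluene at 80 °C gives the cyclic imidoyl chloride (3S)-1-chloro-7-(4,5-dimethoxy-7-methylnaphthalen-1-yl)-6,8-dimethoxy-3-methyl-3,4-dihydroisoquinoline F3. An iron-catalysed Kumada-type coupling (MeMgBr, Fe(acac)3, THF/NMP, 0 °C) then exchanges chlorine for methyl. The route is rejoined at 23, which is reduced with NaBH4 as in step 15.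

Step 11. Facial discrimination by the catalyst may be incomplete on this bulky, poorly soluble trisubstituted acid. That would leave an enantiomeric purity that no later step can correct, because C1 is set relative to C3. Crystallising a 1-phenylethylammonium salt of 16 is the first remedy. The fallback replaces catalysis by an auxiliary.
- From 11, NaBH4 in MeOH gives (4-bromo-3,5-dimethoxyphenyl)methanol F4, and PBr3 in CH2Cl2 gives 2-bromo-5-(bromomethyl)-1,3-dimethoxybenzene F5.
- Evans alkylation with F5 of the sodium enolate (NaHMDS, THF, −78 °C) of commercial (R)-4-benzyl-3-propionyl-1,3-oxazolidin-2-one gives (4R)-4-benzyl-3-[(2S)-3-(4-bromo-3,5-dimethoxyphenyl)-2-methylpropanoyl]-1,3-oxazolidin-2-one F6.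
- The benzyl group of the auxiliary shields one face of the chelated Z-enolate, so the new centre is S, and a minor diastereomer can be removed by chromatography or crystallisation.
- LiOH/H2O2 frees (2S)-3-(4-bromo-3,5-dimethoxyphenyl)-2-methylpropanoic acid F7.
- Suzuki–Miyaura coupling of F7 with 10 under the conditions of step 9, with one more equivalent of K3PO4, rejoins the route at 16.

Further compounds
F1 | step 12 | methyl N-[(2S)-1-[3,5-dimethoxy-4-(4,5-dimethoxy-7-methylnaphthalen-1-yl)phenyl]propan-2-yl]carbamate | C[C@@H](Cc1cc(OC)c(-c2ccc(OC)c3c(OC)cc(C)cc23)c(OC)c1)NC(=O)OC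
F2 | step 12 | (3S)-1,6,8-trimethoxy-3-methyl-7-(4,5-dimethoxy-7-methylnaphthalen-1-yl)-3,4-dihydroisoquinoline | COC1=N[C@@H](C)Cc2cc(OC)c(-c3ccc(OC)c4c(OC)cc(C)cc34)c(OC)c21
F3 | step 14 | (3S)-1-chloro-7-(4,5-dimethoxy-7-methylnaphthalen-1-yl)-6,8-dimethoxy-3-methyl-3,4-dihydroisoquinoline | COc1cc2c(c(OC)c1-c1ccc(OC)c3c(OC)cc(C)cc13)C(Cl)=N[C@@H](C)C2
F4 | step 11 | (4-bromo-3,5-dimethoxyphenyl)methanol | COc1cc(CO)cc(OC)c1Br
F5 | step 11 | 2-bromo-5-(bromomethyl)-1,3-dimethoxybenzene | COc1cc(CBr)cc(OC)c1Br
F6 | step 11 | (4R)-4-benzyl-3-[(2S)-3-(4-bromo-3,5-dimethoxyphenyl)-2-methylpropanoyl]-1,3-oxazolidin-2-one | C[C@@H](Cc1cc(OC)c(Br)c(OC)c1)C(=O)N1[C@H](Cc2ccccc2)COC1=O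
F7 | step 11 | (2S)-3-(4-bromo-3,5-dimethoxyphenyl)-2-methylpropanoic acid | C[C@@H](Cc1cc(OC)c(Br)c(OC)c1)C(=O)O
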